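## Structural features

The target 17 is a single carbocycle, a cyclohexene whose carbons are numbered here C1 (CH–OMe), C2 (=CH), C3 (=C carrying the benzoyloxymethyl carbon C7), C4 (CH–OH), C5 (CH–OBz) and C6 (CH–OH). Four contiguous oxygenated stereocentres run C4–C5–C6–C1, all R in this numbering, with O4/O5 cis, O5/O6 trans and O6/O1 cis; C1 and C4 are both allylic and flank the trisubstituted C2=C3 alkene. The fragile elements are the two benzoates next to free hydroxyls (acyl shifts from O5 to O4 or O6 under basic conditions), the allylic ether and alcohol, and the ring itself, which is two eliminations away from an arene. The carbon skeleton is simple; the real difficulty is to set relative and absolute configuration at four adjacent carbinol carbons and to tell five oxygens apart, so that O1 alone is methylated, O5 and O7 alone are benzoylated and O4 and O6 stay free. The feature exploited by the key step is that C3 carries a carbon (C7) and C6 an oxygen in a 1,4-relationship across the ring, while C4 and C5 carry a cis-diol on the face opposite to O6. C7(=O)–O6 can therefore be read as the lactone bridge of a 2-pyrone cycloadduct, and C4–C5 with its two cis oxygens as a cyclic enediol dienophile added endo to that pyrone. The bridge also keeps O6 chemically distinct from O4/O5 from the first ring-forming step on, and the extra ester carbon that activates the pyrone can be expelled later as CO2 in the step that places the alkene at C2=C3 and reveals O1.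

## Logic of the disconnections

17 ⇐ 16. The O6–Si bond is cut. O6 must stay masked while O5 is acylated, so its release is kept for the end. Nothing is gained in skeleton, but the last step touches no stereocentre. The forward step must cleave Si–O without forming an alkoxide, otherwise the benzoate on O5 can wander to O4 or O6.

16 ⇐ 15 + 13. The O5–acyl bond is cut. This leaves a cis-diol at C4/C5 whose two hydroxyls differ in ring position (pseudoaxial allylic against equatorial). The gain is that the second benzoate comes from the same reagent as the first. The demand is a mono-acylation that picks O5 over O4.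

15 ⇐ 14 ⇐ 12 + 13. The two ketal C–O bonds are re-formed and the O7–acyl bond is cut. With O4/O5 tied in the ketal and O6 silylated, O7 is the only free hydroxyl in 12, so its benzoylation needs no selectivity. The forward ketal cleavage must spare the silyl ether, the allylic benzoate and the allylic ether.

12 ⇐ 11 ⇐ 10. C7 is taken back to the ester oxidation level and the O1–CH3 bond is cut. This gives an enoate with one free hydroxyl, so both forward steps are single-site operations. The methylation must avoid an alkoxide (silyl shift from O6, base-induced elimination), and the reduction must be a clean 1,2-delivery of hydride.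

10 ⇐ 8 (through 9). In the reverse sense a carboxyl carbon is put back on C3 and the C2–O bond is re-closed to an epoxide. The cut is made here because the C1 stereocentre and the position of the alkene both follow from an epoxide on C1=C2 that can be delivered from the side of O6. The gain is that C1 needs no independent stereocontrol and that the activating ester of the cycloaddition leaves in the same step. The forward step must generate the C3 carbanion by decarboxylation under conditions that the epoxide, the silyl ether and the γ-oxygenated enoate product survive.

8 ⇐ 7 ⇐ 6. The O6–Si bond and the two epoxide C–O bonds are cut. The free hydroxyl on C6 in 6 is the element that directs the oxidant to the α face, so epoxidation has to precede silylation. The demand is syn delivery to an alkene that is deactivated by the neighbouring geminal diester.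

6 ⇐ 5. The acyl–O6 bond is re-formed, which closes the bridged lactone. This turns an open hydroxy diester into a rigid bicycle in which O6 is part of the bridge. The forward opening must be done with methoxide at low temperature so that the ketal and the thermally labile bicycle are not harmed.

5 ⇐ 3 + 4. The C3–C4 and C5–C6 bonds are cut. This is the largest simplification of the route: a bicycle with four stereocentres falls apart into two flat, achiral heterocycles. The forward step must be endo-selective, must discriminate the two faces of the pyrone, and must tolerate an acid-sensitive enol ether and a product that loses CO2 on warming.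

3 ⇐ 2 ⇐ 1. The ring C=C is traced back to loss of HCl from 2, and the C–Cl bond of 2 to chlorination of a C–H bond next to oxygen in 1. The gain is access to the dienophile from a bulk ketal. The demands are mono-chlorination and an elimination that allows the volatile enol ether to be removed as it forms.

## Other disconnections considered

Alternative 1: The cut runs through C1–C2 and C3–C4. It divides the ring into a chiral-pool C4 dialdehyde, (2S,3S)-2,3-bis(tert-butyldimethylsilyloxy)butanedial A1, and a three-carbon alkyne, triethyl(prop-2-yn-1-yloxy)silane A2. In the forward step the low-valent tantalum–alkyne complex made from A2 with TaCl5 and Zn would add through both alkyne carbons to the two aldehydes of A1 and close the cyclohexene as the 1,4-diol A3.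
- In its favour: C5 and C6 are bought with the correct trans relation and absolute configuration; C7 arrives at the alcohol oxidation level; the whole carbon–oxygen framework stands after one C–C bond-forming step; and because A1 is C2-symmetric the orientation of the unsymmetrical alkyne is immaterial. On step count to the complete skeleton this alternative is clearly the better of the two plans.
- Against it: additions of such tantalum–alkyne complexes are secure for one carbonyl group, whereas a ring-closing second addition asks the much less nucleophilic remaining C–Ta bond to react. C1 and C4 would both be created by 1,2-induction from α-silyloxy aldehydes, and both must come out cis to the neighbouring silyloxy group. The metal is used stoichiometrically.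
- Comparison: in A3, O5 and O6 bear the same silyl group and O1 and O4 are both free allylic alcohols, so there is no handle for methylating O1 only and benzoylating O5 only. In the chosen plan 5 keeps O6 (lactone), O4/O5 (ketal) and O1 (not yet present) apart from the outset. Mechanistically the chosen cycloaddition fixes three carbinol centres in one event under catalyst control, where this alternative relies on two consecutive substrate-controlled carbonyl additions.

Alternative 2: The cut is at the C4–O and C5–O bonds of an aromatic precursor. Bromobenzene A4 is oxidised by whole cells expressing a toluene-dioxygenase-type Rieske enzyme to (1S,2S)-3-bromocyclohexa-3,5-diene-1,2-diol A5, with both oxygens delivered to one face and the bromine on the future C3. The relay would be ketalisation, dihydroxylation of the distal C1=C6 alkene with OsO4 on the face opposite to the ketal (O1 and O6 cis to each other and anti to O4/O5, the target pattern), and replacement of bromine by C7 through a carbonylation catalysed by Pd(PPh3)4 followed by reduction.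
- In its favour: A5 is formed essentially as one enantiomer and is an article of commerce; the chemistry of such diene diols is thoroughly established; no decarboxylation or alkene transposition is needed; the C2=C3 alkene is in place from the start. On enantiomeric purity and on weight of precedent this alternative is the equal or the better of the chosen plan.
- Against it here: O1 and O6 arrive together as a cis-diol and must be differentiated before O1 can be methylated; C7 needs a separate C–C coupling; the O4/O5 differentiation at the end is the same problem as in the chosen route; the key step needs fermentation equipment if A5 is not purchased.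
- Comparison: in step count the two plans should be about equal, since what is saved on the pyrone sequence is spent on carbonylation and on telling O1 from O6. The chosen plan has the structural advantage that O6 and O1 are introduced at different times and that C7 is carried in by the diene.

Alternative 3: The cut is at C5–O and C6–O, made as an epoxide on a cross-conjugated dienone. 2-[(tert-Butyldimethylsilyloxy)methyl]-4,4-dimethoxycyclohexa-2,5-dien-1-one A6 (ketone carbon = C4, ketal carbon = C1) would be epoxidised at its unsubstituted C5=C6 enone by a hydroperoxide anion paired with a cinchona-derived ammonium phase-transfer catalyst (conjugate addition at C6, ring closure at C5) to give the epoxide A7. In A7 the epoxide oxygen has the target configuration at C6 but the opposite one at C5. The relay therefore has to open the epoxide at C5 with inversion, reduce the C4 ketone cis to O5, and unmask, reduce and methylate C1 cis to O6.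
- In its favour: no metal; a cheap arene precursor by oxidative dearomatisation; all seven carbons and the oxygens on C1 and C4 present before the key step. If the epoxide is opened at C5 by a benzoate nucleophile, O5 would be benzoylated and distinguished from O6 in one operation. On the O4/O5/O6 differentiation problem this alternative is the better of the two, because the chosen plan must rely on a regioselective acylation in step 12.
- Against it: only C6 is set for good in the key step; the enantioselectivity of phase-transfer epoxidation and the choice between the two enone double bonds are less secure than for the pyrone cycloaddition; C4 and C1 depend on two separate substrate-controlled hydride deliveries; the β-oxygenated enone intermediates are prone to elimination and aromatisation.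
- Comparison: the redox and ketal manipulations should make this the longest plan. Mechanistically it builds the four centres one by one, where the chosen step sets three at once.

Key step: step 3

Conventions and assumptions:
- The ring is drawn with C1→C6 clockwise; β is the face of O4 and O5 (towards the viewer), α the face of O6 and O1. Names of intermediates use the target numbering C1–C7.
- Remark on the structures: in 5 the ketal oxygens lie on the face of the carbocycle opposite to the lactone oxygen, which is the arrangement needed at C4, C5 and C6 of 17.
- Remark on the chemistry: the ligand antipode for step 3, 2,2'-(propane-2,2-diyl)bis[(4S)-4-tert-butyl-4,5-dihydro-1,3-oxazole] ((S,S)-t-Bu-BOX), is chosen from the square-planar chelate model of divalent copper. Should the model fail, the (R,R)-ligand is used and nothing else changes.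
- 1, 4 and 13 are taken as commercial.

## Steps

Step 1
Reactants: 1 2,2-dimethyl-1,3-dioxolane
Product: 2 4-chloro-2,2-dimethyl-1,3-dioxolane (racemic)
Conditions: SO2Cl2 (0.5 equiv), AIBN (cat.), neat 1, 65 °C, N2 sweep; distil
Reagents that add atoms: sulfuryl chloride, O=S(=O)(Cl)Cl
Why: Radical chain chlorination at the only C–H bonds next to oxygen, the reaction type that converts ethylene carbonate into chloroethylene carbonate; excess 1 suppresses dichlorination and the gas sweep removes HCl. The new stereocentre is racemic and is destroyed in step 2.

Step 2
Reactants: 2 4-chloro-2,2-dimethyl-1,3-dioxolane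
Product: 3 2,2-dimethyl-1,3-dioxole
Conditions: n-Bu3N (1.5 equiv), 110 °C, product distilled out as formed; stored over K2CO3 at −20 °C
Reagents that add atoms: none
Why: Dehydrochlorination of an α-chloro ether by a tertiary amine (ionisation to the oxocarbenium ion, then loss of the β-proton), as in the passage from chloroethylene carbonate to vinylene carbonate. The volatile enol ether leaves the high-boiling amine salt by distillation, which protects it from acid.

Step 3
Reactants: 4 methyl 2-oxo-2H-pyran-3-carboxylate; 3 2,2-dimethyl-1,3-dioxole
Product: 5 endo bridged lactone: C3 (bridgehead, CO2Me) and C6 (bridgehead) joined by the α-C7(=O)–O bridge, by C1=C2 and by C4–C5 carrying the β-cis-isopropylidenedioxy group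
Conditions: Cu(OTf)2 (10 mol %), (S,S)-t-Bu-BOX (11 mol %), 4 Å MS, CH2Cl2, −40 → −20 °C, dioxole in threefold excess; work-up and evaporation below 25 °C
Reagents that add atoms: none
Why: Inverse-electron-demand Diels–Alder reaction: the lactone and ester carbonyl oxygens of 4 chelate divalent copper, which lowers the LUMO of the pyrone diene so that the electron-rich enol ether 3 adds across pyrone positions 3 and 6, probably asynchronously with the bond to the electrophilic position 6 leading. The closest known reaction type is the Lewis-acid-catalysed cycloaddition of 3-carbomethoxy-2-pyrones with vinyl ethers and related donors, which gives isolable bridged lactones at low temperature. The six-membered carbocycle is closed by a bimolecular suprafacial [4+2] addition that forms C3–C4 and C5–C6 in one step; the lactone and dioxolane rings are carried in, and the lactone becomes the C3-to-C6 bridge. The cis relation of O4 and O5 follows from the ring-locked Z geometry of 3, and the syn attachment of the bridge at C3 and C6 from addition to one face of the planar pyrone. The placement of O4/O5 anti to the lactone bridge is set by the endo transition state, in which the dioxole oxygens lie under the central C=C of the pyrone and the ketal methyl groups point away from the bridge. The absolute sense at all four centres is set by the ligand: in the distorted square-planar chelate one tert-butyl group covers one face of the pyrone, and the (S,S)-ligand is expected to leave open the face that leads to 5. The step needs endo and facial selectivity and the survival of acid-labile 3 and of an adduct that extrudes CO2 on warming, hence sieves, excess 3 and sub-ambient temperature; no regiochemical question arises because 3 is symmetric.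

Step 4
Reactants: 5 endo bridged lactone
Product: 6 dimethyl 6α-hydroxy-4β,5β-(isopropylidenedioxy)cyclohex-1-ene-3,3-dicarboxylate
Conditions: NaOMe (0.2 equiv), MeOH, 0 °C; NH4Cl quench
Reagents that add atoms: methanol, CO
Why: Base-catalysed methanolysis (transesterification) of the strained bridged δ-lactone, whose carbonyl is more electrophilic than the methyl ester; the C6 alkoxide is the leaving group. No stereocentre is touched and C3 becomes a non-stereogenic malonate carbon.

Step 5
Reactants: 6 dimethyl 6α-hydroxy-4β,5β-(isopropylidenedioxy)cyclohex-1-ene-3,3-dicarboxylate
Product: 7 dimethyl 1α,2α-epoxy-6α-hydroxy-4β,5β-(isopropylidenedioxy)cyclohexane-3,3-dicarboxylate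
Conditions: VO(acac)2 (5 mol %), t-BuOOH (1.5 equiv, decane), CH2Cl2, 0 °C → rt
Reagents that add atoms: tert-butyl hydroperoxide, CC(C)(C)OO
Why: Hydroxyl-directed epoxidation of a cyclic allylic alcohol: the peroxide is delivered within the alkoxide–alkylperoxide complex that O6 forms at the vanadium centre of VO(acac)2, so both new C–O bonds form on the α face, cis to O6. The β face is in addition screened by the ketal, so reagent and substrate control agree.

Step 6
Reactants: 7 dimethyl 1α,2α-epoxy-6α-hydroxy-4β,5β-(isopropylidenedioxy)cyclohexane-3,3-dicarboxylate
Product: 8 dimethyl 1α,2α-epoxy-4β,5β-(isopropylidenedioxy)-6α-(triisopropylsilyloxy)cyclohexane-3,3-dicarboxylate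
Conditions: TIPSOTf (1.3 equiv), 2,6-lutidine (2 equiv), CH2Cl2, −40 → 0 °C
Reagents that add atoms: triisopropylsilyl trifluoromethanesulfonate, CC(C)[Si](OS(=O)(=O)C(F)(F)F)(C(C)C)C(C)C
Why: Silyl triflate silylation of a hindered secondary alcohol, buffered by 2,6-lutidine so that the epoxide and ketal are not activated. The triisopropylsilyl group is chosen because it resists 1,2-migration under basic conditions and outlasts the acidic ketal cleavage of step 11.

Step 7
Reactants: 8 dimethyl 1α,2α-epoxy-4β,5β-(isopropylidenedioxy)-6α-(triisopropylsilyloxy)cyclohexane-3,3-dicarboxylate
Product: 10 methyl 1α-hydroxy-4β,5β-(isopropylidenedioxy)-6α-(triisopropylsilyloxy)cyclohex-2-ene-3-carboxylate, via lithium half-ester carboxylate 9 (not isolated)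
Conditions: LiCl (3 equiv), H2O (3 equiv), DMSO, 130 °C
Reagents that add atoms: lithium chloride, [Li+].[Cl-] (its lithium is held in 9 only; 10 takes no heavy atom from a reagent)
Why: Krapcho dealkoxycarbonylation: chloride demethylates one ester of the quaternary malonate by SN2 at methyl, and carboxylate 9 loses CO2 to give the C3 ester enolate, which expels the adjacent epoxide oxygen from C2 (E1cB, the classical β,γ-epoxy ester to γ-hydroxy enoate isomerisation). The C1–O bond is not broken, so C1 keeps the α configuration set in step 5, and the alkene arrives at C2=C3 in conjugation with the remaining ester.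

Step 8
Reactants: 10 methyl 1α-hydroxy-4β,5β-(isopropylidenedioxy)-6α-(triisopropylsilyloxy)cyclohex-2-ene-3-carboxylate
Product: 11 methyl 4β,5β-(isopropylidenedioxy)-1α-methoxy-6α-(triisopropylsilyloxy)cyclohex-2-ene-3-carboxylate
Conditions: Me3OBF4 (3 equiv), 1,8-bis(dimethylamino)naphthalene (3.5 equiv), 4 Å MS, CH2Cl2, 0 °C → rt
Reagents that add atoms: trimethyloxonium tetrafluoroborate, C[O+](C)C.F[B-](F)(F)F
Why: O-Methylation of a hindered secondary alcohol with a trialkyloxonium salt and a non-nucleophilic proton scavenger. No alkoxide is formed, so neither silyl migration from O6 nor base-induced elimination of the γ-oxygenated enoate can start, and the ketal survives the buffered medium.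

Step 9
Reactants: 11 methyl 4β,5β-(isopropylidenedioxy)-1α-methoxy-6α-(triisopropylsilyloxy)cyclohex-2-ene-3-carboxylate
Product: 12 [4β,5β-(isopropylidenedioxy)-1α-methoxy-6α-(triisopropylsilyloxy)cyclohex-2-en-3-yl]methanol
Conditions: i-Bu2AlH (2.5 equiv), CH2Cl2, −78 °C; aq. potassium sodium tartrate
Reagents that add atoms: none
Why: 1,2-Reduction of an α,β-unsaturated ester to the allylic alcohol with i-Bu2AlH at low temperature. The ethers, ketal and silyl ether are inert to the hydride.

Step 10
Reactants: 12 [4β,5β-(isopropylidenedioxy)-1α-methoxy-6α-(triisopropylsilyloxy)cyclohex-2-en-3-yl]methanol; 13 benzoyl chloride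
Product: 14 [4β,5β-(isopropylidenedioxy)-1α-methoxy-6α-(triisopropylsilyloxy)cyclohex-2-en-3-yl]methyl benzoate
Conditions: BzCl (1.2 equiv), pyridine, CH2Cl2, 0 °C
Reagents that add atoms: benzoyl chloride (13), O=C(Cl)c1ccccc1
Why: Acylation of the only free hydroxyl, a primary allylic alcohol, with an acid chloride and pyridine. No selectivity is required.

Step 11
Reactants: 14 [4β,5β-(isopropylidenedioxy)-1α-methoxy-6α-(triisopropylsilyloxy)cyclohex-2-en-3-yl]methyl benzoate
Product: 15 [4β,5β-dihydroxy-1α-methoxy-6α-(triisopropylsilyloxy)cyclohex-2-en-3-yl]methyl benzoate
Conditions: AcOH/H2O (4:1), 50 °C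
Reagents that add atoms: none
Why: Acid-catalysed hydrolysis of the isopropylidene ketal. The hindered secondary triisopropylsilyl ether and the benzoate are far slower to cleave in aqueous acetic acid, and so mild an acid should not ionise the allylic ether.

Step 12
Reactants: 15 [4β,5β-dihydroxy-1α-methoxy-6α-(triisopropylsilyloxy)cyclohex-2-en-3-yl]methyl benzoate; 13 benzoyl chloride
Product: 16 [5β-(benzoyloxy)-4β-hydroxy-1α-methoxy-6α-(triisopropylsilyloxy)cyclohex-2-en-3-yl]methyl benzoate
Conditions: Me2SnCl2 (5 mol %), BzCl (1.1 equiv), i-Pr2NEt (1.5 equiv), THF, 0 °C → rt
Reagents that add atoms: benzoyl chloride (13), O=C(Cl)c1ccccc1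
Why: Organotin-catalysed regioselective monobenzoylation of a cis-1,2-diol: the diol forms a five-membered stannylene chelate with Me2SnCl2 and the equatorial oxygen is acylated. In the favoured half-chair O4 is pseudoaxial (it avoids allylic strain with C7 on C3) and O5 equatorial, so the benzoyl group should go to O5. Room temperature and a hindered amine keep benzoate migration in check.

Step 13
Reactants: 16 [5β-(benzoyloxy)-4β-hydroxy-1α-methoxy-6α-(triisopropylsilyloxy)cyclohex-2-en-3-yl]methyl benzoate
Product: 17 [(3R,4R,5R,6R)-5-(benzoyloxy)-4,6-dihydroxy-3-methoxycyclohex-1-en-1-yl]methyl benzoate (CNP0349013.4)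
Conditions: HF·pyridine, THF/pyridine, 0 °C → rt
Reagents that add atoms: none
Why: Fluoride-mediated cleavage of the Si–O bond under mildly acidic, non-nucleophilic conditions. No alkoxide is generated, so the benzoates on O5 and O7 should not migrate to the free hydroxyls at C4 and C6.

## Compound list

1 | 2,2-dimethyl-1,3-dioxolane | CC1(C)OCCO1 | starting material
2 | 4-chloro-2,2-dimethyl-1,3-dioxolane (racemic) | CC1(C)OCC(Cl)O1 | intermediate
3 | 2,2-dimethyl-1,3-dioxole | CC1(C)OC=CO1 | intermediate
4 | methyl 2-oxo-2H-pyran-3-carboxylate | COC(=O)C1=CC=COC1=O | starting material
5 | endo bridged lactone (C3 ester, C7(=O)–O6 bridge α, C4/C5 ketal β) | COC(=O)[C@@]12C=C[C@@H](OC1=O)[C@@H]1OC(C)(C)O[C@@H]12 | intermediate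
6 | dimethyl 6α-hydroxy-4β,5β-(isopropylidenedioxy)cyclohex-1-ene-3,3-dicarboxylate | O[C@@H]1C=CC(C(=O)OC)(C(=O)OC)[C@H]2OC(C)(C)O[C@@H]12 | intermediate
7 | dimethyl 1α,2α-epoxy-6α-hydroxy-4β,5β-(isopropylidenedioxy)cyclohexane-3,3-dicarboxylate | O[C@@H]1[C@@H]3O[C@@H]3C(C(=O)OC)(C(=O)OC)[C@H]2OC(C)(C)O[C@@H]12 | intermediate
8 | dimethyl 1α,2α-epoxy-4β,5β-(isopropylidenedioxy)-6α-(triisopropylsilyloxy)cyclohexane-3,3-dicarboxylate | CC(C)[Si](C(C)C)(C(C)C)O[C@@H]1[C@@H]3O[C@@H]3C(C(=O)OC)(C(=O)OC)[C@H]2OC(C)(C)O[C@@H]12 | intermediate
9 | lithium salt of the malonic half-ester of 8 (either epimer at C3) | CC(C)[Si](C(C)C)(C(C)C)O[C@@H]1[C@@H]3O[C@@H]3C(C(=O)[O-])(C(=O)OC)[C@H]2OC(C)(C)O[C@@H]12.[Li+] | intermediate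
10 | methyl 1α-hydroxy-4β,5β-(isopropylidenedioxy)-6α-(triisopropylsilyloxy)cyclohex-2-ene-3-carboxylate | O[C@@H]1C=C(C(=O)OC)[C@H]2OC(C)(C)O[C@H]2[C@@H]1O[Si](C(C)C)(C(C)C)C(C)C | intermediate
11 | methyl 4β,5β-(isopropylidenedioxy)-1α-methoxy-6α-(triisopropylsilyloxy)cyclohex-2-ene-3-carboxylate | CO[C@@H]1C=C(C(=O)OC)[C@H]2OC(C)(C)O[C@H]2[C@@H]1O[Si](C(C)C)(C(C)C)C(C)C | intermediate
12 | [4β,5β-(isopropylidenedioxy)-1α-methoxy-6α-(triisopropylsilyloxy)cyclohex-2-en-3-yl]methanol | CO[C@@H]1C=C(CO)[C@H]2OC(C)(C)O[C@H]2[C@@H]1O[Si](C(C)C)(C(C)C)C(C)C | intermediate
13 | benzoyl chloride | O=C(Cl)c1ccccc1 | starting material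
14 | [4β,5β-(isopropylidenedioxy)-1α-methoxy-6α-(triisopropylsilyloxy)cyclohex-2-en-3-yl]methyl benzoate | CO[C@@H]1C=C(COC(=O)c3ccccc3)[C@H]2OC(C)(C)O[C@H]2[C@@H]1O[Si](C(C)C)(C(C)C)C(C)C | intermediate
15 | [4β,5β-dihydroxy-1α-methoxy-6α-(triisopropylsilyloxy)cyclohex-2-en-3-yl]methyl benzoate | CO[C@@H]1C=C(COC(=O)c2ccccc2)[C@@H](O)[C@@H](O)[C@@H]1O[Si](C(C)C)(C(C)C)C(C)C | intermediate
16 | [5β-(benzoyloxy)-4β-hydroxy-1α-methoxy-6α-(triisopropylsilyloxy)cyclohex-2-en-3-yl]methyl benzoate | CO[C@@H]1C=C(COC(=O)c2ccccc2)[C@@H](O)[C@@H](OC(=O)c2ccccc2)[C@@H]1O[Si](C(C)C)(C(C)C)C(C)C | intermediate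
17 | [(3R,4R,5R,6R)-5-(benzoyloxy)-4,6-dihydroxy-3-methoxycyclohex-1-en-1-yl]methyl benzoate | CO[C@@H]1C=C(COC(=O)c2ccccc2)[C@@H](O)[C@@H](OC(=O)c2ccccc2)[C@@H]1O | target

## Step count and least certain steps

Total step count: 13. Longest linear sequence: 13 steps (1 → 17); 11 steps counted from 4.

Step 3 (key step). The most likely failures are insufficient discrimination of the two pyrone faces by the bis(oxazoline) chelate of Cu(OTf)2, Lewis-acid-induced oligomerisation of the enol ether before it can add, and loss of CO2 from the adduct by cycloreversion if the mixture warms. The fallback replaces asymmetric catalysis by resolution; it sets out from 3 and 4 and comes back at 6. The cycloaddition would be run without a chiral ligand (Yb(OTf)3, CH2Cl2, 0 °C), which should give 5 together with its mirror image, the enantiomeric bridged lactone F1. Methanolysis as in step 4 would then give 6 and the enantiomeric hydroxy malonate F2. Esterification of the mixture with (S)-2-methoxy-2-phenylacetic acid (DCC, DMAP, CH2Cl2) would give the (S)-O-methylmandelate ester F3 (from 6) and its diastereomer, the (S)-O-methylmandelate ester F4 (from F2), to be separated by chromatography or crystallisation. K2CO3 in methanol would finally release 6 from F3.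

Step 7. At 130 °C three processes can compete with the intended cascade: chloride opening of the epoxide, migration of the silyl group from O6 to the new C1 alkoxide, and base-induced further elimination of the γ-oxygenated enoate towards an aromatic ester. All three are favoured by the long exposure to hot, weakly basic DMSO that a hindered malonate needs. The fallback uses hydrolytic unmasking and low-temperature decarboxylation; it sets out from 8 and comes back at 10. One ester of 8 would be saponified (KOH, 1.1 equiv, MeOH/H2O, rt) to the malonic half-acid F5. Its triethylammonium salt would then be warmed (Et3N, toluene, 70 °C), so that decarboxylation and epoxide opening proceed in a buffered, chloride-free medium to give 10.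

Step 12. Acylation of the wrong hydroxyl (O4) is possible if the bulky silyl ether on O6 tips the ring into the other half-chair or shields O5; over-acylation and benzoate shift between O4 and O5 are the secondary risks. The fallback uses a temporary tether instead of kinetic selectivity; it sets out from 12 and comes back at 16. The ketal of 12 would be hydrolysed (AcOH/H2O, 50 °C) to the C4,C5,C7-triol F6. Benzaldehyde dimethyl acetal and CSA would close the six-membered acetal across O4 and O7, the O4,O7-benzylidene acetal F7, leaving O5 as the only free hydroxyl. BzCl, pyridine and DMAP would give the O5-benzoate F8, and AcOH/H2O would remove the acetal to give the C4,C7-diol F9. Benzoylation of the primary hydroxyl alone (BzCl 1.0 equiv, 2,4,6-collidine, CH2Cl2, −40 °C) would then give 16.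

Step 5. The alkene is deactivated by the geminal diester, so oxidation of the allylic alcohol to the enone by the alkylperoxide complex of VO(acac)2 may overtake oxygen transfer, or the epoxidation may stall. The fallback uses substrate control in the rigid bicycle instead of hydroxyl direction; it sets out from 5 and comes back at 7. 5 would be epoxidised with dimethyldioxirane (acetone, 0 °C); the endo ketal blocks one face of the alkene bridge, so the oxidant must approach from the lactone side, which should give the epoxy lactone F10 with the epoxide oxygen cis to O6. NaOMe in methanol at 0 °C would then open the bridge to 7.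

Step 1. HCl released in the chlorination may cleave the ketal, and dichlorination may compete, which would starve the key step of dienophile. The fallback uses acyloxylation and thermal elimination; it sets out from 1 and comes back at 3. Kharasch–Sosnovsky oxidation of 1 (tert-butyl peracetate, CuBr cat., excess 1, 80 °C) would give 4-acetoxy-2,2-dimethyl-1,3-dioxolane F11, and flash vacuum pyrolysis at about 450 °C would eliminate acetic acid to give 3.

## Further compounds

F1 | step 3 | enantiomer of bridged lactone 5 | COC(=O)[C@]12C=C[C@H](OC1=O)[C@H]1OC(C)(C)O[C@H]12
F2 | step 3 | enantiomer of hydroxy malonate 6 | O[C@H]1C=CC(C(=O)OC)(C(=O)OC)[C@@H]2OC(C)(C)O[C@H]12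
F3 | step 3 | (S)-2-methoxy-2-phenylacetate (O-methylmandelate) ester of 6 | CO[C@H](C(=O)O[C@@H]1C=CC(C(=O)OC)(C(=O)OC)[C@H]2OC(C)(C)O[C@@H]12)c1ccccc1
F4 | step 3 | (S)-2-methoxy-2-phenylacetate (O-methylmandelate) ester of F2 | CO[C@H](C(=O)O[C@H]1C=CC(C(=O)OC)(C(=O)OC)[C@@H]2OC(C)(C)O[C@H]12)c1ccccc1
F5 | step 7 | malonic half-acid of 8 (either epimer at C3) | CC(C)[Si](C(C)C)(C(C)C)O[C@@H]1[C@@H]3O[C@@H]3C(C(=O)O)(C(=O)OC)[C@H]2OC(C)(C)O[C@@H]12
F6 | step 12 | [4β,5β-dihydroxy-1α-methoxy-6α-(triisopropylsilyloxy)cyclohex-2-en-3-yl]methanol | CO[C@@H]1C=C(CO)[C@@H](O)[C@@H](O)[C@@H]1O[Si](C(C)C)(C(C)C)C(C)C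
F7 | step 12 | O4,O7-benzylidene acetal of F6 (acetal carbon undefined) | CO[C@@H]1C=C2COC(c3ccccc3)O[C@H]2[C@@H](O)[C@@H]1O[Si](C(C)C)(C(C)C)C(C)C
F8 | step 12 | O5-benzoate of F7 | CO[C@@H]1C=C2COC(c3ccccc3)O[C@H]2[C@@H](OC(=O)c2ccccc2)[C@@H]1O[Si](C(C)C)(C(C)C)C(C)C
F9 | step 12 | 5β-(benzoyloxy)-4β-hydroxy-3-(hydroxymethyl)-1α-methoxy-6α-(triisopropylsilyloxy)cyclohex-2-ene | CO[C@@H]1C=C(CO)[C@@H](O)[C@@H](OC(=O)c2ccccc2)[C@@H]1O[Si](C(C)C)(C(C)C)C(C)C
F10 | step 5 | 1α,2α-epoxide of bridged lactone 5 | COC(=O)[C@@]12[C@H]3O[C@H]3[C@@H](OC1=O)[C@@H]1OC(C)(C)O[C@@H]12
F11 | step 1 | 4-acetoxy-2,2-dimethyl-1,3-dioxolane (racemic) | CC(=O)OC1COC(C)(C)O1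
A1 | alternative 1 | (2S,3S)-2,3-bis(tert-butyldimethylsilyloxy)butanedial | O=C[C@@H](O[Si](C)(C)C(C)(C)C)[C@@H](C=O)O[Si](C)(C)C(C)(C)C
A2 | alternative 1 | triethyl(prop-2-yn-1-yloxy)silane | C#CCO[Si](CC)(CC)CC
A3 | alternative 1 | cyclohex-2-ene-1,4-diol with O5 and O6 as tert-butyldimethylsilyl ethers and O7 as triethylsilyl ether | O[C@@H]1C=C(CO[Si](CC)(CC)CC)[C@@H](O)[C@@H](O[Si](C)(C)C(C)(C)C)[C@@H]1O[Si](C)(C)C(C)(C)C
A4 | alternative 2 | bromobenzene | Brc1ccccc1
A5 | alternative 2 | (1S,2S)-3-bromocyclohexa-3,5-diene-1,2-diol | C1=C(Br)[C@@H](O)[C@@H](O)C=C1
A6 | alternative 3 | 2-[(tert-butyldimethylsilyloxy)methyl]-4,4-dimethoxycyclohexa-2,5-dien-1-one | COC1(OC)C=CC(=O)C(CO[Si](C)(C)C(C)(C)C)=C1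
A7 | alternative 3 | 5,6-epoxide of A6 | COC1(OC)C=C(CO[Si](C)(C)C(C)(C)C)C(=O)[C@@H]2O[C@H]12
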